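All constants were set for the occasion; the run is a simulation.

Every partner that leaves the flask ends either in a product, one per substrate reacted, or paired with another in a homo dimer.

left-handed substrate 20 mM; partner 60.0 mM (fed, over 15 s); catalyst 10 µM; right-handed substrate 20 mM; time 40 min

    partner + catalyst + left-handed substrate → catalyst + left-handed product (k1 = 85000 M⁻² s⁻¹)
    partner + catalyst + right-handed substrate → catalyst + right-handed product (k2 = 35000 M⁻² s⁻¹)
    2 partner → homo dimer (k3 = 0.55 M⁻¹ s⁻¹)

- how much of the left-handed substrate and right-handed substrate together has reacted by 40 min
- how much left-handed product there is at 40 min, in percent of the left-handed substrate and right-handed substrate together charged

- catalyst is single-handed; left-handed substrate and right-handed substrate are mirror images of each other, charged as a racemate, each of them at the stated concentration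
- a step written with two of one species runs at k times the square of its concentration and takes two of it each time
- run time (flask): 40 min

Let B be the partner concentration, C the catalyst, s the charge of each substrate, and kL, kR and kD the constants of the left-handed, right-handed and dimer steps. Q is the partner charge. The two productive steps take partner in proportion to B, and dimerisation in proportion to B². The two drains are equal at the balance concentration B*:

B* = C(kL + kR)s / (2 kD) = 21.8 mM

The charge stands above it. Partner dosed at once, with demand held at its starting value, integrates to:

substrate reacted = B* ln(1 + Q/B*), so conversion = 72.1 %

But the substrates run down, so demand falls and this B* is too high. Scaling B* by 1 − c/2, the demand at mid-reaction for a conversion c, gives: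

conversion = 58.2 %

That correction used the inflated first c. One more pass with the new c gives:

conversion = 61.3 %

One objection remains. The feed time 15 s is close to partner's first half-life by dimerisation at the whole charge, 15.2 s. During the feed B stands below the charge, and a lower B shifts the split towards the productive steps, so this reckoning should lie somewhat low. It stops at the total and doesn't split it between the products.

The forecast gives 63 % conversion and 39.5 % left-handed product, above this reckoning, holding that “the fast dimerisation at tens of mM burns most of it”.

The flask gives 63.9 % and 39.9 %, with 0 % of the partner left, so both forecast values hold. The flask stops short of full conversion because of the dimerisation: without that step it reaches 100 % against 63.9 %. In the neighbour flask with 2.50 µM of catalyst, B* drops from 21.8 mM to 5.45 mM. One correction pass there gives 30.1 %, and that neighbour flask gives 32.0 %.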